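I had two earlier runs, green and teal, in which G was fed at a steady rate into a stirred flask under E, and I wanted to learn from them what zeta and gamma would give.

| flask | G | E | temperature | remark | time |
|---|---|---|---|---|---|
| green | 0.080 M (fed, over 6.0 min) | 60 mM (held) | 8 °C | run made earlier; the fed solution adds 0.25 times the starting volume |  |
| teal | 0.18 M (fed, over 6.0 min) | 60 mM (held) | 24 °C | run made earlier; the fed solution adds 0.25 times the starting volume |  |
| zeta | 0.12 M (fed, over 20 min) | 60 mM (held) |  | at 0 °C throughout; the fed solution adds 0.25 times the starting volume | 10 min |
| gamma | 0.12 M (fed, over 6.0 min) | 60 mM (held) |  | at 0 °C until 6.0 min, from then on at 30 °C; the fed solution adds 0.25 times the starting volume | 10 min |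

green run (percent of the G charged): time / min: J / % = 0.833: 9.3; 2.00: 26.8; 4.00: 58.3; 6.00: 89.5

teal run (percent of the G charged): time / s: J / % = 15.0: 1.5; 40.0: 7.5; 80.0: 17.1; 120: 27.3

(each reading ± 0.5 percentage points)

- which of the two ends with the higher amount of J, in percent of the G charged ("neither" if they lie within 2 percentage points) (zeta / gamma / neither)
- J at the end, in percent of the G charged, zeta
- J at the end, in percent of the G charged, gamma

- every charge counts on the volume at the start, and the solution that is fed holds the whole dose
- at the start none of E is in solution
- percentages count the whole charge, also what has not yet gone in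

One thing looked wrong at first. Green read 26.8% of J after 2.00 min and teal read 27.3% after 120 s, although teal stood at 24 °C against 8 °C and took its G 2.25 times as fast. Both had by then been fed a third of their charge, so I looked at the gap between G fed and J.

A plain first-order (pseudo-first-order) backlog did not suit that gap. At the end of green's feed it was 10.5%, worth 0.630 min of feeding, so such a pool turns over 9.52 times within the feed and ought to have levelled. Yet it had widened from 6.53% at 2.00 min. I therefore booked the gap as G lost, and assumed that its share of the fed G grows in step with the dosing rate [G]/tf, an assumption of mine.

Rescaling that share, at the readings where a third was fed, to gamma's dosing rate gave 29.4% for green and 12.1% for teal, so on that assumption teal stood lower by a factor 2.44 at equal dosing rate, and that cleared up the puzzle. Rescaling green's end-of-feed gap in the same way and carrying it down to 0 °C with this ratio gave 24.6%: the slip, the share of fed G missing from J at gamma's dosing rate.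

For gamma the missing share was the slip itself, 24.6%, so I expected J near 75.4%. For zeta, dosed more slowly over 20 min, it came to 7.38%, and with half fed at 10 min, J near 46.3%.

The forecast said gamma, with 46.3% for zeta and 98.5% for gamma, on this ground: “Four minutes at 30 °C give an integrated kt of at least 3 even with decay, so it nearly finishes.” We differed on gamma, where my figure was lower.

The flask gave 46.5% for zeta and 80.1% for gamma, so gamma ended higher.

    G + Z → J (k = 2.23 M⁻¹ s⁻¹, Ea = 53.0 kJ mol⁻¹)
    E ⇌ Z, rate k2*(csat - [Z]) (kL = 0.0182 s⁻¹)
    2 G → Q (k = 3.92 M⁻¹ s⁻¹, Ea = 49.0 kJ mol⁻¹)
    (constants at 0 °C)

At the end of gamma's feed, J stood at 77.9%, with Q at 19.7% and G at 2.33% of the G charged, a missing share of 22.0% against my 24.6%. The neighbour flask was zeta's recipe kept at −25 °C. The same ratio, applied to the slip and rescaled to zeta's dosing rate, makes the missing share 29.7% and J about 35.2%. That flask gave J 31.5%, with Q 13.5% and G 5.0%.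

The readings are calculated for substances that don't exist; scatter was added.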